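**Retrosynthetic overview**

1. Feature: on the C5–C6–C7–C8–C9–C10 segment of the ten-membered ring, the C6 and C9 oxygens are 1,4-related and lie on one face, opposite the C7–C11 branch and the C8 oxygen. This is the imprint of an endoperoxide across a C9=C10–C5=C6 cyclohexadiene that already carries the C14 ester on C10 and a cis-fused C8,C12 γ-lactone.
2. Ten-membered ring: after ozonolysis of the C5=C10 bond, C1–C4 are inserted by Z-selective HWE (C4=C5), reagent-controlled γ-chloroallylboration (C2–C3, C1) and RCM at C1=C10. One base treatment at the end closes the 2,3-oxirane and unveils the C11=C13 methylene.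
3. Lactone and esters: on the rigid cyclohexene the lactone is moved from O8 to O6. O9 is 1,3-trans to C11 and cannot lactonise, so O8 takes the epoxyangelate and O9 the acetate without differentiating O6 from O9.
4. Endoperoxide: singlet-oxygen [4+2] on the cis-fused dienyl lactone ester, made from 4-(carboxymethyl)benzoic acid by Birch reduction, desymmetrising bromolactonisation and HBr elimination.
5. Ring order: γ-lactone on O8, then 1,2-dioxine bridge (opened again), then γ-lactone on O6, then cleavage of the cyclohexene, then the ten-membered carbocycle, then the oxirane.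

Key step: step 5

**Remarks on the chemistry**

- Germacrane numbering of the target is used for every intermediate (C1–C10 ring, C11/C12/C13 lactone carbons, C14 ester carbon, C15 methyl). The β face of the C5–C10 ring is the one carrying C11 (on C7) and O8; O6 and O9 are α.
- The sense of induction of (DHQD)2PHAL in step 2 is assumed to be the one drawn; if the antipode predominates, the pseudoenantiomeric (DHQ)2PHAL is used.
- Compounds 3 and 4 are C10 epimer mixtures that converge in step 4. The C11 configuration in 10–38 is erased in step 26.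

**Route**

Step 1
Reactants: 1 4-(carboxymethyl)benzoic acid
Product: 2 4-(carboxymethyl)cyclohexa-2,5-diene-1-carboxylic acid (cis/trans mixture at C7/C10)
Conditions: Li, NH3(l)/THF, −78 °C; NH4Cl; then aq. HCl
Reagents that add atoms: none
Why: Birch reduction of a benzoate: the carboxylate-bearing ring takes up two electrons and is protonated at the ipso (C10) and para (C7) carbons, leaving the skipped C5=C6 and C8=C9 alkenes; both diastereomers are meso and converge once C10 becomes sp2 in step 4.

Step 2
Reactants: 2 4-(carboxymethyl)cyclohexa-2,5-diene-1-carboxylic acid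
Product: 3 bromolactone acid (cis-fused O8–C12 γ-lactone on the β face, Br on C9 α and trans to O8, free C10 carboxylic acid, C5=C6 alkene)
Conditions: NBS (1.05 equiv), (DHQD)2PHAL (10 mol %), CHCl3/hexane 1:1, −40 °C
Reagents that add atoms: N-bromosuccinimide, O=C1CCC(=O)N1Br
Why: Cinchona-alkaloid-catalysed desymmetrising bromolactonisation (enantioselective halolactonisation of a prochiral cyclohexa-2,5-dienylacetic acid): the C12 carboxylate closes 5-exo onto C8 of one enantiotopic alkene anti to the bromonium ion, which sets C7 and C8 (cis fusion is enforced by the five-membered ring) and puts Br on C9 trans to O8, while the ring acid could only form a four-membered lactone and stays free.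

Step 3
Reactants: 3 bromolactone acid
Product: 4 bromolactone methyl ester
Conditions: TMSCHN2, MeOH/toluene 1:4, 0 °C
Reagents that add atoms: trimethylsilyldiazomethane, C[Si](C)(C)C=[N+]=[N-]
Why: Methyl esterification of the remaining carboxylic acid with a diazoalkane under neutral conditions, which leaves the secondary bromide and the lactone untouched.

Step 4
Reactants: 4 bromolactone methyl ester
Product: 5 cis-fused dienyl lactone methyl ester (methyl 2-oxo-2,3,3a,7a-tetrahydro-1-benzofuran-6-carboxylate; diene C9=C10–C5=C6, ester on C10, lactone O8/C11 on the β face)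
Conditions: DBU (1.5 equiv), CH2Cl2, 0 °C → rt; used at once
Reagents that add atoms: none
Why: Base-mediated dehydrobromination (E1cB/E2): C10–H is α to the ester and allylic, so loss of HBr towards C10 gives the C9=C10–C5=C6 dienoate, and the mild amidine base at low temperature should not yet trigger aromatisation by loss of the C8 carboxylate.

Step 5
Reactants: 5 cis-fused dienyl lactone methyl ester
Product: 6 endoperoxide (2,3-dioxabicyclo[2.2.2]octene: C6–O–O–C9 bridge on the α face, C5=C10 alkene with the ester on C10, cis-fused C8 γ-lactone on the β face)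
Conditions: O2, 5,10,15,20-tetraphenylporphyrin (1 mol %), white LEDs, CH2Cl2, −20 °C
Reagents that add atoms: dioxygen (as singlet oxygen), O=O
Why: Photosensitised singlet oxygen adds suprafacially as the 2π partner across the s-cis C9=C10–C5=C6 diene held in the six-membered ring, in a concerted [4+2] cycloaddition that forms the C6–O and C9–O bonds together and moves the alkene to C5=C10. The closest known reaction type is the singlet-oxygen Diels–Alder reaction of cyclohexa-1,3-dienes, which gives 2,3-dioxabicyclo[2.2.2]oct-5-enes anti to allylic substituents. The one new ring, the six-membered 1,2-dioxine C6–O–O–C9–C10=C5, is closed by cycloaddition, both ends bonding in the same event. C6 and C9 are set together by the cis-fused lactone, whose C11 methylene and O8 cover the β face at C7 and C8, so oxygen should arrive on the α face and both new C–O bonds end up trans to C7–C11 and C8–O. The step needs π-facial selectivity, secured by that lactone, and [4+2] over ene selectivity, secured by the locked s-cis diene, which should react faster than the allylic C7–H and C8–H; the C10 ester only slows the electrophilic oxygen. Low temperature and the absence of base keep the diene from aromatising and the product from Kornblum–DeLaMare rearrangement.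

Step 6
Reactants: 6 endoperoxide
Product: 7 diol (6α-OH, 9α-OH, cis-fused 8β,12-lactone, C5=C10 enoate)
Conditions: thiourea (2.2 equiv), MeOH, 0 °C → rt
Reagents that add atoms: none
Why: Reductive cleavage of the O–O bond of a bicyclic endoperoxide with thiourea, which touches neither C–O bond nor the enoate, so the cis-1,4-diol keeps the C6 and C9 configurations set in step 5.

Step 7
Reactants: 7 diol
Product: 8 6,9-bis(triethylsilyl) ether of 7
Conditions: TESOTf (2.5 equiv), 2,6-lutidine, CH2Cl2, −78 → 0 °C
Reagents that add atoms: triethylsilyl trifluoromethanesulfonate, CC[Si](CC)(CC)OS(=O)(=O)C(F)(F)F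
Why: Silylation of both allylic secondary alcohols with a silyl triflate, so that only the lactone α-carbon is deprotonated in step 8.

Step 8
Reactants: 8 bis(triethylsilyl) ether
Product: 10 11-(hydroxymethyl) lactone (C13 on the convex face of the cis-fused lactone, cis to H7), via lithium enolate 9 (not isolated)
Conditions: LiN(SiMe3)2 (1.1 equiv), THF, −78 °C; then CH2O (gas, from cracked paraformaldehyde), −78 → −40 °C; NH4Cl
Reagents that add atoms: formaldehyde, C=O
Why: Aldol addition of the lactone lithium enolate to monomeric formaldehyde (α-hydroxymethylation), the electrophile entering C11 from the convex face of the cis-fused bicycle; the amide base is expected to take the unhindered lactone α-proton faster than the hindered γ-proton of the enoate at C6.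

Step 9
Reactants: 10 11-(hydroxymethyl) lactone
Product: 11 13-O-tert-butyldimethylsilyl ether of 10
Conditions: TBSCl, imidazole, CH2Cl2, 0 °C
Reagents that add atoms: tert-butyldimethylsilyl chloride, CC(C)(C)[Si](C)(C)Cl
Why: Silylation of the primary alcohol so that it cannot compete with O8 in step 14 and is not acylated or eliminated before the lactone has been moved.

Step 10
Reactants: 11 silyl-protected lactone
Product: 12 hydroxy Weinreb amide (free 8β-OH; C12 as N-methoxy-N-methylamide; 6,9-bis-TES; 13-OTBS)
Conditions: MeNHOMe·HCl, AlMe3, CH2Cl2, 0 °C → rt; Rochelle salt work-up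
Reagents that add atoms: N,O-dimethylhydroxylamine hydrochloride, CNOC.Cl
Why: Weinreb aminolysis of a lactone with the aluminium amide made from AlMe3 and MeNHOMe·HCl, which should open the cis-fused γ-lactone faster than it attacks the hindered conjugated methyl ester and frees O8–H without touching the C8–O bond.

Step 11
Reactants: 13 angelic acid
Product: 14 (Z)-2-methylbut-2-en-1-ol
Conditions: LiAlH4, Et2O, 0 °C → rt
Reagents that add atoms: none
Why: LiAlH4 reduction of the carboxylic acid to the allylic alcohol with retention of the Z alkene.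

Step 12
Reactants: 14 (Z)-2-methylbut-2-en-1-ol
Product: 15 ((2R,3S)-2,3-dimethyloxiran-2-yl)methanol
Conditions: Ti(OiPr)4 (10 mol %), D-(−)-diethyl tartrate (12 mol %), t-BuOOH, 4 Å molecular sieves, CH2Cl2, −20 °C
Reagents that add atoms: tert-butyl hydroperoxide, CC(C)(C)OO
Why: Sharpless asymmetric epoxidation: with the allylic alcohol drawn in the usual way D-(−)-diethyl tartrate delivers oxygen to the face that gives the (2R,3S)-epoxy alcohol, and the Z geometry fixes the two methyl groups trans on the oxirane.

Step 13
Reactants: 15 epoxy alcohol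
Product: 16 (2S,3S)-2,3-dimethyloxirane-2-carboxylic acid
Conditions: TEMPO (20 mol %), PhI(OAc)2 (2.2 equiv), MeCN/H2O 1:1, rt
Reagents that add atoms: water, O
Why: TEMPO/PhI(OAc)2 oxidation of the primary alcohol through the aldehyde hydrate to the glycidic acid, which has no α-hydrogen and cannot epimerise.

Step 14
Reactants: 12 hydroxy Weinreb amide; 16 (2S,3S)-2,3-dimethyloxirane-2-carboxylic acid
Product: 18 8-O-[(2S,3S)-2,3-dimethyloxirane-2-carbonyl] Weinreb amide, via mixed anhydride 17 (not isolated)
Conditions: 16, 2,4,6-trichlorobenzoyl chloride, Et3N, toluene, rt; then 12, DMAP, toluene, 40 °C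
Reagents that add atoms: none
Why: Yamaguchi esterification: DMAP attacks the mixed anhydride at the less hindered carbonyl and the acylpyridinium acylates the hindered secondary O8–H, the Weinreb amide being too poor an electrophile to relactonise under these conditions.

Step 15
Reactants: 18 O8-acylated Weinreb amide
Product: 20 trans-fused 6α,12-lactone with free 9α-OH and 13-OH and the 8β-epoxyangelate, via triol amide 19 (not isolated)
Conditions: camphorsulfonic acid (1.2 equiv), MeOH/CH2Cl2 1:1, 0 °C → rt; then toluene, 50 °C
Reagents that add atoms: none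
Why: Acidic methanolysis of the three silyl ethers followed by acid-catalysed lactonisation of the γ-hydroxy Weinreb amide: with O8 acylated the only hydroxyl that can reach C12 is O6 (trans-fused five-membered ring), since O9 is 1,3-trans to the C7 side chain on the cyclohexene and would need a bridged bicycle, so O6 and O9 are told apart by geometry; the liberated amine is held as its sulfonate salt and the glycidic ester should survive the mild acid.

Step 16
Reactants: 20 lactone diol
Product: 21 9,13-diacetate of 20
Conditions: Ac2O, pyridine, DMAP (cat.), CH2Cl2, 0 °C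
Reagents that add atoms: acetic anhydride, CC(=O)OC(C)=O
Why: Acetylation of the remaining secondary C9–OH and primary C13–OH: the first acetate is that of the target, the second turns C13–O into the leaving group for the final elimination.

Step 17
Reactants: 21 diacetate
Product: 23 C5 aldehyde / C10 α-keto methyl ester (6α,12-lactone with 11-CH2OAc, 8β-epoxyangelate, 9α-OAc), via ozonide 22 (not isolated)
Conditions: O3, CH2Cl2, −78 °C; then PPh3, −78 °C → rt
Reagents that add atoms: ozone, [O-][O+]=O
Why: Ozonolysis with reductive work-up: the C5=C10 enoate is the only alkene, and cleavage gives the C5 aldehyde and the C10 α-keto ester with C6, C7, C8 and C9 unchanged.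

Step 18
Reactants: 24 diphenyl phosphite; 25 tert-butyl bromoacetate
Product: 26 tert-butyl 2-(diphenoxyphosphoryl)acetate
Conditions: Et3N, CH2Cl2, 0 °C → rt
Reagents that add atoms: none
Why: Michaelis–Becker-type P-alkylation of the H-phosphonate with the α-bromo ester under amine base, the usual entry to diaryl phosphonoacetates.

Step 19
Reactants: 26 tert-butyl 2-(diphenoxyphosphoryl)acetate
Product: 28 tert-butyl 2-(diphenoxyphosphoryl)propanoate (racemic), via sodium phosphonate 27 (not isolated)
Conditions: NaH (1.0 equiv), THF, 0 °C; MeI, 0 °C → rt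
Reagents that add atoms: iodomethane, CI
Why: C-methylation of the stabilised phosphonoacetate anion with iodomethane.

Step 20
Reactants: 23 keto aldehyde; 28 tert-butyl 2-(diphenoxyphosphoryl)propanoate
Product: 30 (Z)-C4=C5 tert-butyl enoate (C3 ester carbon cis to C6) with the C10 α-keto ester intact, via sodium phosphonate 29 (not isolated)
Conditions: 28, NaH (1.0 equiv), THF, 0 °C; added slowly to 23, THF, −78 → −50 °C
Reagents that add atoms: none
Why: Ando-type Z-selective Horner–Wadsworth–Emmons olefination: the electron-poor diaryl phosphonate makes collapse of the syn adduct fast and irreversible, so the ester carbon C3 ends up cis to C6 across C4=C5; the aldehyde is far more electrophilic than the hindered keto group, and inverse addition at −78 °C keeps free base low so that the keto ester is not enolised towards loss of the C8 acyloxy group.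

Step 21
Reactants: 30 (Z)-enoate keto ester
Product: 31 C10 methylene compound (methyl 2-substituted acrylate; 9-OAc now allylic)
Conditions: Tebbe reagent Cp2Ti(μ-CH2)(μ-Cl)AlMe2 (1.2 equiv), pyridine (cat.), THF/toluene, −40 → 0 °C
Reagents that add atoms: Tebbe reagent, C=[Ti](C1C=CC=C1)C1C=CC=C1.C[Al](C)Cl
Why: Tebbe methylenation of the ketone: the titanium methylidene is non-basic, so the α-acetoxy ketone is neither enolised nor epimerised, and at low temperature it should react with the ketone well before any ester or lactone carbonyl.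

Step 22
Reactants: 31 tert-butyl ester
Product: 32 (Z)-enoic acid (C3 CO2H)
Conditions: CF3CO2H/CH2Cl2 1:4, 0 °C
Reagents that add atoms: none
Why: Acidolysis of the tert-butyl ester (E1 loss of isobutene); the glycidic ester epoxide is deactivated towards acid opening by its carbonyl group, and the acetates and the lactone are stable to trifluoroacetic acid.

Step 23
Reactants: 32 (Z)-enoic acid
Product: 34 (Z)-enal (C3 aldehyde cis to C6), via acid chloride 33 (not isolated)
Conditions: 1-chloro-N,N,2-trimethylprop-1-en-1-amine, CH2Cl2, 0 °C; then LiAlH(OtBu)3 (1.05 equiv), THF, −78 °C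
Reagents that add atoms: none
Why: Conversion of the acid into its chloride under neutral conditions with an α-chloroenamine, then reduction with the hindered hydride LiAlH(OtBu)3 at −78 °C, which stops at the aldehyde and does not touch esters; low temperature throughout should preserve the Z geometry.

Step 24
Reactants: 34 (Z)-enal
Product: 36 syn-chlorohydrin diene ((3S)-OH, (2S)-Cl, C1 as a vinyl group; C10 acrylate), via borinate 35 (not isolated)
Conditions: allyl chloride, LiN(c-C6H11)2, (+)-Ipc2BOMe [from (−)-α-pinene], Et2O, −78 °C; BF3·OEt2; then 34, −95 °C; 8-hydroxyquinoline, MeOH, rt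
Reagents that add atoms: allyl chloride, C=CCCl
Why: Asymmetric γ-chloroallylboration of an aldehyde with a (Z)-γ-chloroallyl diisopinocampheylborane (Brown-type allylboration through a chair six-membered transition state): the Z geometry of the reagent gives the syn chlorohydrin, the isopinocampheyl groups of the (+)-Ipc2BOMe-derived reagent are expected to direct attack to the Re face of the aldehyde and so set C3 and C2 both as S, and the non-nucleophilic oxinate work-up spares the acetoxy acrylate.

Step 25
Reactants: 36 syn-chlorohydrin diene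
Product: 37 ten-membered chlorohydrin (C1=C10 enoate with C2 cis to C9, 3-OH, 2-Cl, Z-C4=C5, 6α,12-lactone with 11-CH2OAc, 8β-epoxyangelate, 9α-OAc)
Conditions: second-generation Hoveyda–Grubbs catalyst [RuCl2(H2IMes)(=CH-C6H4-2-OiPr)] (10 mol %), 1,4-benzoquinone (20 mol %), toluene (1 mM), 80 °C
Reagents that add atoms: none
Why: Ring-closing metathesis: ruthenium loads on the monosubstituted C1 vinyl group and closes onto the 1,1-disubstituted acrylate with loss of ethene, the ten-membered ring being expected to form with C2 and C9 cis on C1=C10 (the less strained cis,cis-cyclodecadiene); the phosphine-free catalyst avoids attack of free phosphine on the acetoxy acrylate, and the epoxide is deliberately not yet present so that heating cannot trigger a divinyl-oxirane Cope rearrangement.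

Step 26
Reactants: 37 ten-membered chlorohydrin
Product: 39 CNP0604635.2 (target), via acetoxymethyl epoxide 38 (not isolated)
Conditions: DBU (3 equiv), CH2Cl2, 0 °C → rt
Reagents that add atoms: none
Why: Two base-mediated eliminations in one flask: intramolecular Williamson displacement of the C2 chloride by the C3 alkoxide, with inversion at C2, turns the syn chlorohydrin into the cis-2,3-epoxide, and E1cB loss of acetate from the β-acetoxy lactone creates the C11=C13 methylene, so both sensitive groups appear only in the last step.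

**Compound list**

1 | 4-(carboxymethyl)benzoic acid | OC(=O)Cc1ccc(C(=O)O)cc1 | starting material
2 | 4-(carboxymethyl)cyclohexa-2,5-diene-1-carboxylic acid (cis/trans mixture) | OC(=O)CC1C=CC(C(=O)O)C=C1 | intermediate
3 | bromolactone acid: 7-bromo-2-oxo-2,3,3a,6,7,7a-hexahydro-1-benzofuran-6-carboxylic acid, cis ring fusion, Br trans to the lactone oxygen, C10 epimers | OC(=O)C1C=C[C@@H]2CC(=O)O[C@@H]2[C@H]1Br | intermediate
4 | methyl ester of 3 | COC(=O)C1C=C[C@@H]2CC(=O)O[C@@H]2[C@H]1Br | intermediate
5 | cis-fused dienyl lactone methyl ester, methyl 2-oxo-2,3,3a,7a-tetrahydro-1-benzofuran-6-carboxylate | COC(=O)C1=C[C@H]2OC(=O)C[C@H]2C=C1 | intermediate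
6 | endoperoxide: C6–O–O–C9 bridge anti to the cis-fused C8 lactone, C5=C10 enoate | COC(=O)C1=C[C@H]2OO[C@@H]1[C@H]3OC(=O)C[C@@H]23 | intermediate
7 | 6α,9α-diol with cis-fused 8β,12-lactone and C5=C10 methyl enoate | COC(=O)C1=C[C@@H](O)[C@@H]2CC(=O)O[C@@H]2[C@H]1O | intermediate
8 | 6,9-bis(triethylsilyl) ether of 7 | COC(=O)C1=C[C@@H](O[Si](CC)(CC)CC)[C@@H]2CC(=O)O[C@@H]2[C@H]1O[Si](CC)(CC)CC | intermediate
9 | lithium enolate of 8 (C11=C12) | COC(=O)C1=C[C@@H](O[Si](CC)(CC)CC)[C@@H]2C=C([O-])O[C@@H]2[C@H]1O[Si](CC)(CC)CC.[Li+] | intermediate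
10 | 11-(hydroxymethyl) derivative of 8, C13 cis to H7 on the lactone | COC(=O)C1=C[C@@H](O[Si](CC)(CC)CC)[C@@H]2[C@@H](CO)C(=O)O[C@@H]2[C@H]1O[Si](CC)(CC)CC | intermediate
11 | 13-O-TBS ether of 10 | COC(=O)C1=C[C@@H](O[Si](CC)(CC)CC)[C@@H]2[C@@H](CO[Si](C)(C)C(C)(C)C)C(=O)O[C@@H]2[C@H]1O[Si](CC)(CC)CC | intermediate
12 | hydroxy Weinreb amide: free 8β-OH, C12 N-methoxy-N-methylamide, 6,9-bis-TES, 13-OTBS | COC(=O)C1=C[C@@H](O[Si](CC)(CC)CC)[C@H]([C@@H](CO[Si](C)(C)C(C)(C)C)C(=O)N(C)OC)[C@H](O)[C@H]1O[Si](CC)(CC)CC | intermediate
13 | angelic acid | C/C=C(/C)C(=O)O | starting material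
14 | (Z)-2-methylbut-2-en-1-ol | C/C=C(/C)CO | intermediate
15 | ((2R,3S)-2,3-dimethyloxiran-2-yl)methanol | OC[C@@]1(C)O[C@H]1C | intermediate
16 | (2S,3S)-2,3-dimethyloxirane-2-carboxylic acid | OC(=O)[C@@]1(C)O[C@H]1C | intermediate
17 | mixed anhydride of 16 with 2,4,6-trichlorobenzoic acid | O=C(OC(=O)[C@@]1(C)O[C@H]1C)c1c(Cl)cc(Cl)cc1Cl | intermediate
18 | 8-O-[(2S,3S)-2,3-dimethyloxirane-2-carbonyl] derivative of 12 | COC(=O)C1=C[C@@H](O[Si](CC)(CC)CC)[C@H]([C@@H](CO[Si](C)(C)C(C)(C)C)C(=O)N(C)OC)[C@H](OC(=O)[C@@]2(C)O[C@H]2C)[C@H]1O[Si](CC)(CC)CC | intermediate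
19 | triol amide: 6α-OH, 9α-OH and 13-OH free, 8β-epoxyangelate, C12 Weinreb amide | COC(=O)C1=C[C@@H](O)[C@H]([C@@H](CO)C(=O)N(C)OC)[C@H](OC(=O)[C@@]2(C)O[C@H]2C)[C@H]1O | intermediate
20 | trans-fused 6α,12-lactone with 11-CH2OH, 8β-epoxyangelate, free 9α-OH, C5=C10 methyl enoate | COC(=O)C1=C[C@H]2OC(=O)[C@H](CO)[C@@H]2[C@H](OC(=O)[C@@]3(C)O[C@H]3C)[C@H]1O | intermediate
21 | 9,13-diacetate of 20 | COC(=O)C1=C[C@H]2OC(=O)[C@H](COC(C)=O)[C@@H]2[C@H](OC(=O)[C@@]3(C)O[C@H]3C)[C@H]1OC(C)=O | intermediate
22 | ozonide (1,2,4-trioxolane across C5 and C10) of 21, bridgehead configuration undefined | COC(=O)C12OOC(O1)[C@H]3OC(=O)[C@H](COC(C)=O)[C@@H]3[C@H](OC(=O)[C@@]4(C)O[C@H]4C)[C@H]2OC(C)=O | intermediate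
23 | C5 aldehyde / C10 α-keto methyl ester: 6α,12-lactone with 11-CH2OAc, 8-epoxyangelate, 9-OAc | O=C[C@H]1OC(=O)[C@H](COC(C)=O)[C@@H]1[C@H](OC(=O)[C@@]2(C)O[C@H]2C)[C@@H](OC(C)=O)C(=O)C(=O)OC | intermediate
24 | diphenyl phosphite | O=[PH](Oc1ccccc1)Oc1ccccc1 | starting material
25 | tert-butyl bromoacetate | CC(C)(C)OC(=O)CBr | starting material
26 | tert-butyl 2-(diphenoxyphosphoryl)acetate | CC(C)(C)OC(=O)CP(=O)(Oc1ccccc1)Oc1ccccc1 | intermediate
27 | sodium salt of 26 | CC(C)(C)OC(=O)[CH-]P(=O)(Oc1ccccc1)Oc1ccccc1.[Na+] | intermediate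
28 | tert-butyl 2-(diphenoxyphosphoryl)propanoate (racemic) | CC(C)(C)OC(=O)C(C)P(=O)(Oc1ccccc1)Oc1ccccc1 | intermediate
29 | sodium salt of 28 | CC(C)(C)OC(=O)[C-](C)P(=O)(Oc1ccccc1)Oc1ccccc1.[Na+] | intermediate
30 | (Z)-C4=C5 tert-butyl enoate with C10 α-keto methyl ester | CC(C)(C)OC(=O)/C(C)=C\[C@H]1OC(=O)[C@H](COC(C)=O)[C@@H]1[C@H](OC(=O)[C@@]2(C)O[C@H]2C)[C@@H](OC(C)=O)C(=O)C(=O)OC | intermediate
31 | C10 methylene compound (methyl acrylate at C10) of 30 | CC(C)(C)OC(=O)/C(C)=C\[C@H]1OC(=O)[C@H](COC(C)=O)[C@@H]1[C@H](OC(=O)[C@@]2(C)O[C@H]2C)[C@@H](OC(C)=O)C(=C)C(=O)OC | intermediate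
32 | (Z)-enoic acid (C3 CO2H) | OC(=O)/C(C)=C\[C@H]1OC(=O)[C@H](COC(C)=O)[C@@H]1[C@H](OC(=O)[C@@]2(C)O[C@H]2C)[C@@H](OC(C)=O)C(=C)C(=O)OC | intermediate
33 | (Z)-enoyl chloride of 32 | ClC(=O)/C(C)=C\[C@H]1OC(=O)[C@H](COC(C)=O)[C@@H]1[C@H](OC(=O)[C@@]2(C)O[C@H]2C)[C@@H](OC(C)=O)C(=C)C(=O)OC | intermediate
34 | (Z)-enal (C3 CHO cis to C6) | O=C/C(C)=C\[C@H]1OC(=O)[C@H](COC(C)=O)[C@@H]1[C@H](OC(=O)[C@@]2(C)O[C@H]2C)[C@@H](OC(C)=O)C(=C)C(=O)OC | intermediate
35 | O3-diisopinocampheylborinate of 36 | C=C[C@H](Cl)[C@@H](OB([C@H]3C[C@H]4C[C@@H]([C@@H]3C)C4(C)C)[C@H]3C[C@H]4C[C@@H]([C@@H]3C)C4(C)C)/C(C)=C\[C@H]1OC(=O)[C@H](COC(C)=O)[C@@H]1[C@H](OC(=O)[C@@]2(C)O[C@H]2C)[C@@H](OC(C)=O)C(=C)C(=O)OC | intermediate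
36 | syn-chlorohydrin diene: (3S)-OH, (2S)-Cl, C1 vinyl, Z-C4=C5, C10 acrylate | C=C[C@H](Cl)[C@@H](O)/C(C)=C\[C@H]1OC(=O)[C@H](COC(C)=O)[C@@H]1[C@H](OC(=O)[C@@]2(C)O[C@H]2C)[C@@H](OC(C)=O)C(=C)C(=O)OC | intermediate
37 | ten-membered chlorohydrin: C1=C10 enoate (C2 cis to C9), 3-OH, 2-Cl, 11-CH2OAc lactone | CC(=O)OC[C@H]1C(=O)O[C@@H]2/C=C(/C)[C@H](O)[C@@H](Cl)/C=C(/C(=O)OC)[C@H](OC(C)=O)[C@@H](OC(=O)[C@@]3(C)O[C@H]3C)[C@@H]12 | intermediate
38 | cis-2,3-epoxide with the 11-CH2OAc lactone still in place | CC(=O)OC[C@H]1C(=O)O[C@@H]2/C=C(/C)[C@@H]3O[C@@H]3/C=C(/C(=O)OC)[C@H](OC(C)=O)[C@@H](OC(=O)[C@@]4(C)O[C@H]4C)[C@@H]12 | intermediate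
39 | CNP0604635.2 | C=C1C(=O)O[C@@H]2/C=C(/C)[C@@H]3O[C@@H]3/C=C(/C(=O)OC)[C@H](OC(C)=O)[C@@H](OC(=O)[C@@]3(C)O[C@H]3C)[C@@H]12 | target

**Step count**

Total: 26 steps (21 on the main line, 3 to acid 16, 2 to phosphonate 28).
Longest linear sequence: 21 steps (steps 1–10, 14–17, 20–26).

**Three steps most likely to fail**

1. Step 25 (ring-closing metathesis). The open chlorohydrin chain is not preorganised and the 1,1-disubstituted acrylate is hindered, so ring closure may be outrun by intermolecular cross-metathesis or may not start at all. Fallback: the order of the last two operations is inverted, setting out from 36. Treatment of 36 with DBU (CH2Cl2, 0 °C) closes the cis-epoxide and eliminates the C13 acetate to give the epoxy tetraene F1. In F1 the cis-oxirane and the Z-C4=C5 alkene hold C1 and C10 within reach, so metathesis with the same catalyst at high dilution in CH2Cl2 at no more than 40 °C should close the ten-membered ring. The route is rejoined at 39. The temperature limit is needed because F1 is a cis-divinyl oxirane. Closure onto the lactone methylene would give a more strained eight-membered ring and is expected to lose out.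

2. Step 20 (Z-olefination next to the keto ester). The phosphonate anion may enolise the α-acetoxy keto ester, which then expels the C8 acyloxy group, or the olefination may lose its Z preference. Fallback: the keto group is taken out of play before the olefination, setting out from 21. Compound 21 is ozonised as in step 17 and the ozonide 22 is reduced in the same flask with NaBH4 (MeOH/CH2Cl2, −78 → −20 °C) to the C5,C10 diol F2, whose C10 is a non-enolisable α-hydroxy ester (epimer mixture). Selective oxidation of the primary C5 alcohol (TEMPO cat., PhI(OAc)2, CH2Cl2) gives the hydroxy aldehyde F3. The Ando olefination with 28 as in step 20 then gives the hydroxy (Z)-enoate F4. Dess–Martin periodinane restores the keto ester, and the route is rejoined at 30.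

3. Step 2 (desymmetrising bromolactonisation). Enantioselection may be low or reversed, because the substrate is a diacid and a mixture of two meso diastereomers. Fallback: classical resolution, setting out from 2. Uncatalysed bromolactonisation (NBS, MeCN, 0 °C) gives the racemate, that is 3 together with its antipode F5. Crystallisation with 1-phenylethylamine (whichever enantiomer forms the less soluble salt of the wanted acid) gives the ammonium salt F6. Acidification returns enantiopure 3, where the route is rejoined.

**Further compounds**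

F1 | step 25 | epoxy tetraene: cis-2,3-epoxide with C1 vinyl, Z-C4=C5, α-methylene 6,12-lactone, C10 acrylate | C=C[C@H]1O[C@H]1/C(C)=C\[C@H]2OC(=O)C(=C)[C@@H]2[C@H](OC(=O)[C@@]3(C)O[C@H]3C)[C@@H](OC(C)=O)C(=C)C(=O)OC
F2 | step 20 | C5,C10 diol (primary C5–OH, C10 α-hydroxy methyl ester, C10 epimers) | OC[C@H]1OC(=O)[C@H](COC(C)=O)[C@@H]1[C@H](OC(=O)[C@@]2(C)O[C@H]2C)[C@@H](OC(C)=O)C(O)C(=O)OC
F3 | step 20 | C5 aldehyde with C10 α-hydroxy methyl ester | O=C[C@H]1OC(=O)[C@H](COC(C)=O)[C@@H]1[C@H](OC(=O)[C@@]2(C)O[C@H]2C)[C@@H](OC(C)=O)C(O)C(=O)OC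
F4 | step 20 | (Z)-C4=C5 tert-butyl enoate with C10 α-hydroxy methyl ester | CC(C)(C)OC(=O)/C(C)=C\[C@H]1OC(=O)[C@H](COC(C)=O)[C@@H]1[C@H](OC(=O)[C@@]2(C)O[C@H]2C)[C@@H](OC(C)=O)C(O)C(=O)OC
F5 | step 2 | antipode of bromolactone acid 3 | OC(=O)C1C=C[C@H]2CC(=O)O[C@H]2[C@@H]1Br
F6 | step 2 | 1-phenylethylammonium salt of 3 (one enantiomer of the amine, drawn without its configuration) | [O-]C(=O)C1C=C[C@@H]2CC(=O)O[C@@H]2[C@H]1Br.CC([NH3+])c1ccccc1
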